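## Retrosynthetic overview

1. Target ⇒ (loss of two aryl silyl groups) ⇒ break C1–C8: a tertiary C8 cation is captured by the prenyl-bearing enol carbon C1 of a dearomatized, monocyclic benzophenone. This is the biosynthesis-type closure, with a proton in place of the prenyl cation because the C7 prenyl is already in the chain.
2. Break C5–C6: alkylative dearomatization of catechol-silylated 3,5-diprenylmaclurin with a primary triflate that carries C7 and a 3-methylidene group as the cation precursor.
3. Triflate ⇒ (R)-lavandulol + prenyl bromide; an allylic dianion alkylation turns the isopropenyl methyl into the 4-methylpent-3-enyl arm.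
4. Aromatic part ⇒ maclurin ⇒ phloroglucinol + 3,4-dihydroxybenzonitrile, followed by two C-prenylations.
5. Ring order: ring A (C1–C5, C9) is the purchased phloroglucinol ring, dearomatized at C5; ring B (C1, C9, C5–C8) is closed last. C7 comes from lavandulol, C5 from the dearomatization, C1 and C8 from the cyclization.

Assumption: (R)-(−)-lavandulol (the natural enantiomer) is purchased; locants C1–C9 are those of the target's bicyclo[3.3.1]nonane (C8 = quaternary Me/4-methylpent-3-enyl carbon, C7 = CH–prenyl, C3 = aroyl carbon), and the SMILES is read as (1S,5S,7S,8R) with the C7 prenyl endo.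

## Route

Step 1
Reactants: 1 phloroglucinol; 2 3,4-dihydroxybenzonitrile
Product: 4 maclurin, via ketiminium chloride 3 (not isolated)
Conditions: ZnCl2, HCl (g), Et2O, 0 °C → rt; then H2O, reflux
Reagents that add atoms: water, O
Why: Hoesch acylation: the HCl/ZnCl2-activated nitrile attacks the very electron-rich ring of 1 once (the iminium product is deactivated) and the ketiminium salt 3 is hydrolysed to the ketone; no stereocentre.

Step 2
Reactants: 4 maclurin; 5 prenyl bromide
Product: 6 3,5-diprenylmaclurin
Conditions: 5 (2.2 equiv), 10% aq KOH, Na2B4O7, 0 °C, Ar; then 1 M HCl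
Reagents that add atoms: none
Why: Base-mediated C-prenylation of the acylphloroglucinol phenolate in water (solvated oxygens favour attack through the two free ring carbons), while borate holds the catechol as a cyclic complex so it is neither O-alkylated nor air-oxidised; no stereocentre.

Step 3
Reactants: 6 3,5-diprenylmaclurin
Product: 7 3,5-diprenylmaclurin 3',4'-bis(tert-butyldimethylsilyl) ether
Conditions: TBSCl (2.2 equiv), imidazole, DMF, 0 °C
Reagents that add atoms: tert-butyldimethylsilyl chloride, CC(C)(C)[Si](C)(C)Cl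
Why: Imidazole-promoted silyl ether formation, selective because the catechol hydroxyls are the only unhindered, non-chelated phenols (4-OH lies between two prenyl groups, 2-OH and 6-OH are hydrogen-bonded to the ketone); no stereocentre.

Step 4
Reactants: 8 (R)-lavandulol; 5 prenyl bromide
Product: 10 (2R)-7-methyl-2-(3-methylbut-2-en-1-yl)-3-methylideneoct-6-en-1-ol, via dilithio dianion 9 (not isolated)
Conditions: n-BuLi (2.3 equiv), TMEDA, Et2O, 0 °C → rt; then 5, −78 °C → rt; H2O
Reagents that add atoms: none
Why: Alkoxide-directed allylic lithiation and dianion alkylation of a 3-methylbut-3-en-1-ol unit: the lithium alkoxide steers the base to the isopropenyl methyl through a six-membered chelate, the 2-substituted allyl anion gives the same product from either terminus on SN2 reaction with 5, and C2 (the later C7) is not touched and keeps the R configuration of lavandulol.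

Step 5
Reactants: 10 (2R)-7-methyl-2-(3-methylbut-2-en-1-yl)-3-methylideneoct-6-en-1-ol
Product: 11 (2R)-7-methyl-2-(3-methylbut-2-en-1-yl)-3-methylideneoct-6-en-1-yl trifluoromethanesulfonate
Conditions: Tf2O, pyridine, CH2Cl2, −78 °C; cold filtration through silica, used at once
Reagents that add atoms: trifluoromethanesulfonic anhydride, O=S(=O)(OS(=O)(=O)C(F)(F)F)C(F)(F)F
Why: O-sulfonylation of the primary alcohol gives the only leaving group reactive enough for C-alkylation at a fully substituted carbon by this β-branched chain; the stereocentre is untouched.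

Step 6
Reactants: 7 3,5-diprenylmaclurin 3',4'-bis(tert-butyldimethylsilyl) ether; 11 (2R)-7-methyl-2-(3-methylbut-2-en-1-yl)-3-methylideneoct-6-en-1-yl trifluoromethanesulfonate
Product: 13 (6S)-4-{3,4-bis[(tert-butyldimethylsilyl)oxy]benzoyl}-3,5-dihydroxy-2,6-bis(3-methylbut-2-en-1-yl)-6-[(2S)-7-methyl-2-(3-methylbut-2-en-1-yl)-3-methylideneoct-6-en-1-yl]cyclohexa-2,4-dien-1-one, via trilithium triphenoxide 12 (not isolated)
Conditions: LiN(SiMe3)2 (3.1 equiv), THF, −78 → 0 °C; then 11 (1.3 equiv), −78 °C → rt; aq HCl; chromatography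
Reagents that add atoms: none
Why: Alkylative dearomatization: the lithium-chelated trianion reacts through a prenyl-bearing ring carbon (SN2 on the primary triflate; the two such carbons are equivalent) and this creates quaternary C5, but the remote C7 centre gives no useful facial bias, so 13 (ring 6S = C5 S) forms with its C5 epimer in about 1:1 ratio and is separated by chromatography (the epimer would lead to the 7-exo series).

Step 7
Reactants: 13 the (6S) dearomatized benzophenone of step 6
Product: 15 (1S,5S,7S,8R)-3-(3,4-dihydroxybenzoyl)-4-hydroxy-8-methyl-1,5,7-tris(3-methylbut-2-en-1-yl)-8-(4-methylpent-3-en-1-yl)bicyclo[3.3.1]non-3-ene-2,9-dione, via cyclized bis-silyl ether 14 (not isolated)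
Conditions: HCO2H (neat), rt, 24 h; evaporate; then KHF2, MeOH, rt
Reagents that add atoms: none
Why: Biomimetic cationic cyclization (Markovnikov, Friedel–Crafts-type C-alkylation of the enolized trione by a tertiary carbocation, with reversible O-capture and formate capture draining to the C–C product): formic acid protonates the 1,1-disubstituted alkene to the C8 cation, and the prenyl-bearing enol carbon C1 (not the aroyl-bearing C3, which is tied up in the chelated enol) closes ring B on the face fixed by C5; the chain folds boat-like with the C7 prenyl outward and anti to the forming bond (hence endo, 7S retained), the larger 4-methylpent-3-enyl arm of the planar cation lies beside H7 while methyl takes the crowded site between C6 and the C7 CH2 (8R), C1 (S) follows from the bridging, and KHF2 then cleaves both aryl silyl ethers.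

## Compound list

1 | phloroglucinol (benzene-1,3,5-triol) | Oc1cc(O)cc(O)c1 | starting material
2 | 3,4-dihydroxybenzonitrile | N#Cc1ccc(O)c(O)c1 | starting material
3 | (3,4-dihydroxyphenyl)(2,4,6-trihydroxyphenyl)methaniminium chloride | [NH2+]=C(c1ccc(O)c(O)c1)c1c(O)cc(O)cc1O.[Cl-] | intermediate
4 | maclurin, (3,4-dihydroxyphenyl)(2,4,6-trihydroxyphenyl)methanone | O=C(c1ccc(O)c(O)c1)c1c(O)cc(O)cc1O | intermediate
5 | prenyl bromide (1-bromo-3-methylbut-2-ene) | CC(C)=CCBr | starting material
6 | 3,5-diprenylmaclurin, (3,4-dihydroxyphenyl)[2,4,6-trihydroxy-3,5-bis(3-methylbut-2-en-1-yl)phenyl]methanone | O=C(c1ccc(O)c(O)c1)c1c(O)c(CC=C(C)C)c(O)c(CC=C(C)C)c1O | intermediate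
7 | {3,4-bis[(tert-butyldimethylsilyl)oxy]phenyl}[2,4,6-trihydroxy-3,5-bis(3-methylbut-2-en-1-yl)phenyl]methanone | O=C(c1ccc(O[Si](C)(C)C(C)(C)C)c(O[Si](C)(C)C(C)(C)C)c1)c1c(O)c(CC=C(C)C)c(O)c(CC=C(C)C)c1O | intermediate
8 | (R)-lavandulol, (2R)-5-methyl-2-(prop-1-en-2-yl)hex-4-en-1-ol | OC[C@H](CC=C(C)C)C(C)=C | starting material
9 | dilithio dianion of 8 (lithium alkoxide, 2-substituted allyllithium) | [Li]OC[C@H](CC=C(C)C)C(=C)C[Li] | intermediate
10 | (2R)-7-methyl-2-(3-methylbut-2-en-1-yl)-3-methylideneoct-6-en-1-ol | OC[C@H](CC=C(C)C)C(=C)CCC=C(C)C | intermediate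
11 | (2R)-7-methyl-2-(3-methylbut-2-en-1-yl)-3-methylideneoct-6-en-1-yl trifluoromethanesulfonate | O=S(=O)(OC[C@H](CC=C(C)C)C(=C)CCC=C(C)C)C(F)(F)F | intermediate
12 | trilithium triphenoxide of 7 | [Li]Oc1c(CC=C(C)C)c(O[Li])c(C(=O)c2ccc(O[Si](C)(C)C(C)(C)C)c(O[Si](C)(C)C(C)(C)C)c2)c(O[Li])c1CC=C(C)C | intermediate
13 | (6S)-4-{3,4-bis[(tert-butyldimethylsilyl)oxy]benzoyl}-3,5-dihydroxy-2,6-bis(3-methylbut-2-en-1-yl)-6-[(2S)-7-methyl-2-(3-methylbut-2-en-1-yl)-3-methylideneoct-6-en-1-yl]cyclohexa-2,4-dien-1-one | CC(C)=CCCC(=C)[C@@H](CC=C(C)C)C[C@]1(CC=C(C)C)C(=O)C(CC=C(C)C)=C(O)C(C(=O)c2ccc(O[Si](C)(C)C(C)(C)C)c(O[Si](C)(C)C(C)(C)C)c2)=C1O | intermediate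
14 | (1S,5S,7S,8R)-3-{3,4-bis[(tert-butyldimethylsilyl)oxy]benzoyl}-4-hydroxy-8-methyl-1,5,7-tris(3-methylbut-2-en-1-yl)-8-(4-methylpent-3-en-1-yl)bicyclo[3.3.1]non-3-ene-2,9-dione | CC(C)=CCC[C@]1(C)[C@@H](CC=C(C)C)C[C@]2(CC=C(C)C)C(=O)[C@@]1(CC=C(C)C)C(=O)C(C(=O)c1ccc(O[Si](C)(C)C(C)(C)C)c(O[Si](C)(C)C(C)(C)C)c1)=C2O | intermediate
15 | (1S,5S,7S,8R)-3-(3,4-dihydroxybenzoyl)-4-hydroxy-8-methyl-1,5,7-tris(3-methylbut-2-en-1-yl)-8-(4-methylpent-3-en-1-yl)bicyclo[3.3.1]non-3-ene-2,9-dione (CNP0108469.1, guttiferone A constitution) | CC(C)=CCC[C@]1(C)[C@@H](CC=C(C)C)C[C@]2(CC=C(C)C)C(=O)[C@@]1(CC=C(C)C)C(=O)C(C(=O)c1ccc(O)c(O)c1)=C2O | target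

## Step count and risks

Total steps: 7. Longest linear sequence: 5 (steps 1, 2, 3, 6, 7); the side-chain branch is steps 4 and 5.

Most likely to fail, in order:

Step 7 (cationic cyclization). The risks are O-cyclization to pyrans, protonation of the four trisubstituted alkenes (including cation–olefin closure of the methylidene/4-methylpent-3-enyl 1,5-diene), a hydride shift from C7 that would scramble it, and only modest facial preference at C8. The fallback triggers the same C1–C8 closure with a soft metal electrophile instead of a proton. It sets out from 13: mercury bis(trifluoroacetate), Hg(OCOCF3)2 (divalent mercury), in MeNO2 at −20 °C engages the 1,1-disubstituted alkene well ahead of the trisubstituted ones, and the enol carbon opens the mercurinium ion at the tertiary carbon. Aqueous NaCl gives the chloromercurial of the cyclized bis-silyl ether F1. NaBH4 in aq NaOH/THF replaces mercury by hydrogen and the route is rejoined at 14, which KHF2/MeOH takes to 15.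

Step 6 (alkylative dearomatization). The risks are O- instead of C-alkylation by the β-branched triflate at a fully substituted carbon, and no control at C5 (half of the material is the wrong epimer). The fallback reverses the order of the two C–C bonds at C5, so that the hindered, stereogenic alkylation is done with the reactive allylic bromide. It sets out from 4: one equivalent of 5 under the conditions of step 2 gives 3-prenylmaclurin F2, and TBSCl/imidazole gives its catechol bis-silyl ether F3. LiN(SiMe3)2 and 11 then alkylate the free, unhindered ring carbon to the aromatic side-chain benzophenone F4, with no new stereocentre. Dearomatizing prenylation of F4 with 5 (LiN(SiMe3)2, THF, 0 °C) comes back to the route at 13, after separation from its C5 epimer and from the regioisomer prenylated at the other substituted carbon.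

Step 4 (dianion homologation of lavandulol). The risks are competing lithiation at the allylic C2–H (erosion of ee) or at the prenyl group, and SN2' coupling of 5. The fallback builds the same alcohol by auxiliary-controlled alkylation. It sets out from 5, with purchased (E)-geranic acid and (4R)-4-benzyl-1,3-oxazolidin-2-one: acylation of the auxiliary (PivCl, Et3N, LiCl, THF) gives the N-geranoyl oxazolidinone F5. NaN(SiMe3)2 at −78 °C followed by 5 effects an Evans deconjugative α-alkylation (γ-deprotonation at the methyl cis to the carbonyl, α-attack anti to the benzyl group) to the α-prenylated imide F6, with 2R configuration. LiBH4 in Et2O/MeOH removes the auxiliary reductively and the route is rejoined at 10.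

## Further compounds

F1 | step 7 | (1S,5S,7S,8S)-3-{3,4-bis[(tert-butyldimethylsilyl)oxy]benzoyl}-8-[(chloromercurio)methyl]-4-hydroxy-1,5,7-tris(3-methylbut-2-en-1-yl)-8-(4-methylpent-3-en-1-yl)bicyclo[3.3.1]non-3-ene-2,9-dione | CC(C)=CCC[C@]1(C[Hg]Cl)[C@@H](CC=C(C)C)C[C@]2(CC=C(C)C)C(=O)[C@@]1(CC=C(C)C)C(=O)C(C(=O)c1ccc(O[Si](C)(C)C(C)(C)C)c(O[Si](C)(C)C(C)(C)C)c1)=C2O
F2 | step 6 | (3,4-dihydroxyphenyl)[2,4,6-trihydroxy-3-(3-methylbut-2-en-1-yl)phenyl]methanone | O=C(c1ccc(O)c(O)c1)c1c(O)cc(O)c(CC=C(C)C)c1O
F3 | step 6 | {3,4-bis[(tert-butyldimethylsilyl)oxy]phenyl}[2,4,6-trihydroxy-3-(3-methylbut-2-en-1-yl)phenyl]methanone | O=C(c1ccc(O[Si](C)(C)C(C)(C)C)c(O[Si](C)(C)C(C)(C)C)c1)c1c(O)cc(O)c(CC=C(C)C)c1O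
F4 | step 6 | {3,4-bis[(tert-butyldimethylsilyl)oxy]phenyl}{2,4,6-trihydroxy-3-(3-methylbut-2-en-1-yl)-5-[(2S)-7-methyl-2-(3-methylbut-2-en-1-yl)-3-methylideneoct-6-en-1-yl]phenyl}methanone | O=C(c1ccc(O[Si](C)(C)C(C)(C)C)c(O[Si](C)(C)C(C)(C)C)c1)c1c(O)c(C[C@H](CC=C(C)C)C(=C)CCC=C(C)C)c(O)c(CC=C(C)C)c1O
F5 | step 4 | (4R)-4-benzyl-3-[(2E)-3,7-dimethylocta-2,6-dienoyl]-1,3-oxazolidin-2-one | CC(C)=CCC/C(C)=C/C(=O)N1[C@H](Cc2ccccc2)COC1=O
F6 | step 4 | (4R)-4-benzyl-3-[(2R)-7-methyl-2-(3-methylbut-2-en-1-yl)-3-methylideneoct-6-enoyl]-1,3-oxazolidin-2-one | CC(C)=CCCC(=C)[C@@H](CC=C(C)C)C(=O)N1[C@H](Cc2ccccc2)COC1=O
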